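**One-step world.** In a one-step world D would turn into X and X would stay. These runs bend over instead: north-east ended at 36.2%, and west, with twice the J and 1 M of D against 2 M, at 32.4%.

the same everywhere: E 65 mM (held)
- north-east: D 2 M; J 1 M; run made earlier
- south: D 2 M; J 1.5 M; run made earlier
- west: D 1 M; J 2 M; run made earlier
- flask: D 2.0 M; J 2.00 M; time 8.0 min

| north-east: time / min | north-east: X / % | south: time / min | south: X / % | west: time / min | west: X / % |
|---|---|---|---|---|---|
| 1.33 | 16.7 | 0.417 | 4.9 | 0.417 | 7.8 |
| 2.50 | 27.6 | 0.833 | 12.3 | 0.833 | 12.0 |
| 4.00 | 34.3 | 2.00 | 21.5 | 2.00 | 23.4 |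
| 5.00 | 36.2 | 5.00 | 31.8 | 5.00 | 32.4 |

(standard deviation of a reading: 1 percentage point)

- at the start none of Q is dissolved
- the analysis behind the earlier runs scatters by 1 percentage point, standard deviation
- reactions considered so far: E <-> Q; D + Q <-> X; D -> Z; Q -> L; D + J -> G

- how much X there is at 8.0 min, in percent of the D charged
- the change that raises the amount of X at 8.0 min, in percent of the D charged most ("none" if none brings more than 2 percentage points) (spring / midnight / none)
- amount of X at 8.0 min, in percent of the D charged, after midnight

- spring: doubling the saturation concentration of E, all else as stated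
- midnight: doubling the transfer coefficient of E, all else as stated

**Leak number.** I assumed that D and X form one stock, leaking to G at a pseudo-first-order rate proportional to c_J, and that percentages ignore c_D. The ratio of those two readings, scaled to the flask's c_J and time, gave 0.355. That is a leak of 29.9%. With c_D and c_J charged alike, c_J averages 85.1% of its charge, so the leak number, e-foldings of the stock lost by the reading, is 0.302.

**One number tested.** It wasn't enough. North-east's rise gave 0.466 min⁻¹ and a leak-free level of 44.8%, hence 32.3% for the flask. South read 31.8% where the leak predicted 34.2%.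

**The forecast.** It gave 32.5% for the flask, chose spring, the doubling of the saturation concentration of E, and put midnight, the doubling of the transfer coefficient of E, at 34%, holding that “Doubling transfer helps only slightly”.

**The result.** E ⇌ Q, rate k1*(csat - [Q]) (kL = 3.40 s⁻¹); D + Q ⇌ X (K = 13.0 M⁻¹, k = 0.0470 M⁻¹ s⁻¹); D → Z (k = 1.10 × 10⁻⁴ s⁻¹); Q → L (k = 9.70 × 10⁻⁶ s⁻¹); D + J → G (k = 6.70 × 10⁻⁴ M⁻¹ s⁻¹)

The flask gave 32.4%; spring added 16 percentage points, and midnight gave 32.4%. G stood at 29.3% after 8.00 min, against 26.1% from the leak number. For the reading at 20 min, with J at 53.4%, the leak number is 0.680, which predicts 22.7% X; that flask held 23.7%.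

The runs are calculated from invented constants; the scatter is artificial.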